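## Analysis of the target

Compound 25 is a (3R)-isoflavan. Benzene ring A is fused to the dihydropyran ring C (O1, C2, C3, C4, C4a, C8a), and C3 carries a second benzene ring B. Ring A has a free hydroxyl at C7 and, at C8 between O1 and that hydroxyl, a 3-hydroxy-3-methylbutyl chain. Ring B is a resorcinol (2'-OH, 4'-OH) with a 2-methylbut-3-en-2-yl (1,1-dimethylallyl) group at C5'. C3 is the only stereocentre and lies between two methylene groups (C2 and C4), so no neighbouring centre can relay its configuration. It must be set by a catalyst or reagent, and any intermediate with a carbonyl group at C2 can lose it again by enolisation. The sensitive groups rule out acid and hydrogenation late in the route: the tertiary alcohol cyclises onto the C7 phenol to a 2,2-dimethylchroman, the 1,1-dimethylallyl group cyclises onto the 4'-phenol or is saturated, and both resorcinol rings oxidise easily. Two substitution problems add to this: ring A is 1,2,3,4-tetrasubstituted with a carbon chain between two oxygens, and ring B needs a quaternary benzylic carbon at C5' and not at C3'. The strategy reads ring C as two pieces. O1, C8a, C4a and C4 are the oxygen, two ring carbons and exocyclic methylene of an ortho-quinone methide of ring A; C2 and C3 with ring B are the carbonyl and α-carbon of an arylacetaldehyde. Joining C3 to C4 and O1 to C2 in one catalytic step makes ring C and the stereocentre together.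

## Retrosynthetic reasoning

**25 from 24.** The three phenolic hydroxyls are traced back to allyl ethers, so the last bonds cut are three O–allyl bonds. Allyl is chosen because it is removed by palladium-catalysed allyl transfer under neutral conditions; benzyl ethers would need hydrogenation and acetal groups would need acid. The forward step must strip three allyl groups without C-allylation of the electron-rich rings.

**24 from 23, and 23 from 22.** The O1–C2 bond of 24 is cut to give phenol and primary alcohol in 23, and 23 is the hydride reduction product of lactol 22. Direct deoxygenation of 22 is avoided: it needs acid and passes through an oxocarbenium ion that can lose the C3 proton. Opening ring C by hydride and closing it again by a neutral Mitsunobu reaction costs one step and keeps C3 away from cations and from a free carbonyl group.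

**22 from 10 and 19.** Here C3–C4 and O1–C2 are cut. These two bonds flank the stereocentre and divide the molecule into two fragments of similar size, each carrying one aromatic ring. Forward, a chiral secondary amine converts 19 into enamine 21, which attacks the methylene of ortho-quinone methide 20; the phenoxide then closes the ring. Since 20 cannot be stored, it is released from sulfone 10 by mild base in the presence of the amine. Cutting at C3–C1' or C2–C3 instead would leave ring C unmade or demand an asymmetric arylation.

**10 from 7 and 8, and 7 from 6.** The C–S bond of 10 goes back to benzylic alcohol 9 and sulfinate 8, and 9 to salicylaldehyde 7. The formyl carbon (the later C4) is disconnected from C4a. In 6 the only free position ortho to the hydroxyl is the required one, so a chelation-directed ortho-formylation has no regiochemical choice, and the hydroxyl/allyloxy pattern needs no further protecting-group steps.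

**6 from 5, and 5 from 2 and 3.** The allyl ether of 6 sits on one of two equivalent hydroxyls of 5. The chain is cut at the bond between C8 and its first carbon. Electrophilic substitution of a resorcinol, or of 11, goes para to oxygen and not between the oxygens. A prenyl group placed there would need Markovnikov hydration beside free phenols, which closes a dimethylchroman ring, and after allylation the alkenes could no longer be told apart. The chain is therefore brought in already oxygenated, from alkynol 3, and attached by Sonogashira coupling at the iodine-bearing carbon of 2 (from 1). Hydrogenation then saturates the alkyne and removes the benzyl ethers, and this must happen before any allyl ether is present.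

**19 from 17.** The C2–C3 bond is cut by one-carbon homologation: the aldehyde carbon of 17 becomes C3 and a Wittig carbon becomes C2. Enol ether 18 is the storage form, because electron-rich arylacetaldehydes such as 19 self-condense.

**17 from 11 and 12.** The bond from C5' to the quaternary carbon is cut by a retro-Claisen step. A 1,1-dimethylallyl group ortho to a phenolic oxygen is the signature of a [3,3] shift of a prenyl ether, here that of 14. The shift must be steered away from C3 (between the oxygens), so the chelated 2-hydroxyl of 13 is first converted into a bulky silyl ether. That silyl group is exchanged for allyl in the same operation that allylates the new phenol of 15 (through 16), so the exchange costs no separate step.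

## Alternatives that were turned down

**Alternative 1: ring A by benzannulation.**
- Disconnection: ring A itself, at C8–C8a, C6–C7 and C4a–C8a.
- Forward key step: the (R)-configured unsaturated diazo ketone A2 is irradiated with silyloxyalkyne A3 and then heated. Wolff rearrangement, [2+2] cycloaddition, four-electron ring opening and six-electron ring closure give phenol A1.
- For: the chain lands between the two oxygens by construction. On this point it is stronger than the chosen route, which spends a coupling, a hydrogenation and a statistical alkylation on the same problem. The C8a hydroxyl emerges free.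
- Against: the C3 stereocentre must already be in A2, so a separate asymmetric step is still needed. Ring C is not formed. A1 carries five silyl ethers of three kinds, of which one primary ether must be cleaved selectively before ring closure. A2 and A3 each need several steps with sensitive functions (diazo transfer, ynol ether).
- Comparison: the hard parts (C3 and ring C) are moved elsewhere and the step count is higher. The chosen strategy offers, in place of the regiocontrol, one step that makes ring C and C3 from two simple aromatic fragments.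

**Alternative 2: conjunctive coupling around a vinylboronate.**
- Disconnection: C3–C1' and C4–C4a, with boron on C3.
- Forward key step: aryllithium A5 is added to vinylboronate A6 and coupled with aryl bromide A7 under Pd(OAc)2 and a chiral ferrocenyl bisphosphine. The ring B aryl group shifts from boron to carbon and reductive elimination joins C4 to C4a, giving boronate A4.
- For: three components meet in one step, and the stereocentre is a configurationally stable C–B centre. On stereochemical robustness it is stronger than the chosen route, whose C3 centre is first formed next to a masked aldehyde.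
- Against: no ring is closed and C2 is missing. What follows is homologation of a hindered secondary boronate, oxidation, selective unmasking of the C8a oxygen, ring closure, and finally acid removal of the methoxymethyl groups, which the tertiary alcohol and the 1,1-dimethylallyl group beside free phenols do not tolerate. A7 needs the same chain-between-oxygens chemistry as 10 plus a bromination, and aryl bromides need halide scavenging in this coupling.
- Comparison: at least five steps follow the key step, against three here. The chosen strategy offers C2 at the right oxidation level, the O1–C2 bond and neutral deprotection.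

**Alternative 3: double aromatic Claisen rearrangement.**
- Disconnection: the two bonds from C8 and from C5' to their side chains, on a finished isoflavan.
- Forward key step: heating bis-ether A9 moves the 7-O-(1,1-dimethylallyl) group to C8 as a prenyl group and the 4'-O-prenyl group to C5' as a 1,1-dimethylallyl group, giving A8.
- For: both C5 units are installed in one reagent-free step. On steps spent on the side chains it is stronger than the chosen route.
- Against: it does not address ring C or C3, so A9 must be made enantioenriched by other means. Two regiochemical choices (C8 against C6, C5' against C3') are made in one flask, and the tertiary aryl ether of A9 is not accessible by simple alkylation. Afterwards the 8-prenyl group must be hydrated in the presence of the other alkene and of the C7 phenol, which would close a dimethylchroman ring.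
- Comparison: more risk remains after the key step than before it. The chosen strategy offers an already oxygenated chain and a key step that solves the central problem.

Key step: step 13

Assumption: the open-face model for enamines of diarylprolinol silyl ethers is taken to hold for the aryl-conjugated enamine 21, which assigns the (R)-amine to the (3R) product; should the sense prove reversed, the (S)-amine is used with no other change.

## Route

Step 1
Reactants: 1 2-iodobenzene-1,3-diol
Product: 2 1,3-bis(benzyloxy)-2-iodobenzene
Conditions: BnBr (2.2 equiv), K2CO3, DMF, rt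
Reagents that add atoms: benzyl bromide, BrCc1ccccc1
Why: Williamson etherification of both phenols; benzyl ethers prevent benzofuran formation in step 2 and are removed at no extra cost in step 3.

Step 2
Reactants: 2 1,3-bis(benzyloxy)-2-iodobenzene; 3 2-methylbut-3-yn-2-ol
Product: 4 4-[2,6-bis(benzyloxy)phenyl]-2-methylbut-3-yn-2-ol
Conditions: PdCl2(PPh3)2 (3 mol %), CuI (6 mol %), Et3N/THF, 65 °C
Reagents that add atoms: none
Why: Sonogashira coupling of an aryl iodide with a terminal alkyne; the iodide fixes the chain between the two oxygens, and the coupling tolerates the two ortho substituents on warming.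

Step 3
Reactants: 4 4-[2,6-bis(benzyloxy)phenyl]-2-methylbut-3-yn-2-ol
Product: 5 2-(3-hydroxy-3-methylbutyl)benzene-1,3-diol
Conditions: H2 (1 bar), Pd/C (10 wt % Pd on carbon), EtOAc/EtOH, rt
Reagents that add atoms: none
Why: Heterogeneous hydrogenation saturates the alkyne to the CH2CH2 link and hydrogenolyses both benzyl ethers in one operation; a neutral solvent is used so that the tertiary C–O bond is kept.

Step 4
Reactants: 5 2-(3-hydroxy-3-methylbutyl)benzene-1,3-diol
Product: 6 2-(3-hydroxy-3-methylbutyl)-3-(prop-2-en-1-yloxy)phenol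
Conditions: allyl bromide (1.0 equiv), K2CO3 (1.0 equiv), acetone, 50 °C; recovered 5 returned to the step
Reagents that add atoms: allyl bromide, C=CCBr
Why: Williamson mono-alkylation of a symmetrical resorcinol, in which either hydroxyl gives the same product; a statistical mixture with the bis-ether and unreacted 5 is expected, and carbonate does not alkylate the tertiary alcohol.

Step 5
Reactants: 6 2-(3-hydroxy-3-methylbutyl)-3-(prop-2-en-1-yloxy)phenol
Product: 7 2-hydroxy-3-(3-hydroxy-3-methylbutyl)-4-(prop-2-en-1-yloxy)benzaldehyde
Conditions: MgCl2 (2 equiv), Et3N (4 equiv), (CH2O)n (6 equiv), MeCN, reflux; aq NH4Cl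
Reagents that add atoms: paraformaldehyde (as formaldehyde), C=O
Why: Magnesium-mediated ortho-formylation: formaldehyde is delivered inside the magnesium phenoxide chelate to the only free ortho position, and a second equivalent acts as hydride acceptor to reach the aldehyde. The basic medium spares the tertiary alcohol and the allyl ether.

Step 6
Reactants: 7 2-hydroxy-3-(3-hydroxy-3-methylbutyl)-4-(prop-2-en-1-yloxy)benzaldehyde; 8 sodium 4-methylbenzenesulfinate
Product: 10 2-(3-hydroxy-3-methylbutyl)-6-{[(4-methylphenyl)sulfonyl]methyl}-3-(prop-2-en-1-yloxy)phenol, via benzylic alcohol 9 (not isolated)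
Conditions: NaBH4, THF/H2O, 0 °C; then 8 (3 equiv), AcOH, rt to 40 °C
Reagents that add atoms: none
Why: Borohydride reduction gives the ortho-hydroxybenzylic alcohol, which ionises under weak acid because of its ortho-hydroxy and para-allyloxy groups and is captured at sulfur by the sulfinate (S-alkylation to the sulfone). Acetic acid is too weak to ionise the tertiary alcohol, and the labile benzylic alcohol is not isolated.

Step 7
Reactants: 11 2,4-dihydroxybenzaldehyde; 12 1-bromo-3-methylbut-2-ene
Product: 13 2-hydroxy-4-[(3-methylbut-2-en-1-yl)oxy]benzaldehyde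
Conditions: 12 (1.05 equiv), K2CO3 (1.1 equiv), acetone, rt
Reagents that add atoms: none
Why: Williamson alkylation; the 2-hydroxyl is hydrogen-bonded to the aldehyde and much less nucleophilic, so the 4-hydroxyl reacts selectively.

Step 8
Reactants: 13 2-hydroxy-4-[(3-methylbut-2-en-1-yl)oxy]benzaldehyde
Product: 14 4-[(3-methylbut-2-en-1-yl)oxy]-2-[(triisopropylsilyl)oxy]benzaldehyde
Conditions: iPr3SiCl, imidazole, DMF, rt
Reagents that add atoms: triisopropylsilyl chloride, CC(C)[Si](Cl)(C(C)C)C(C)C
Why: Silylation of the chelated phenol removes the hydrogen bond that would steer the rearrangement of step 9 to C3 and places a bulky group beside C3.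

Step 9
Reactants: 14 4-[(3-methylbut-2-en-1-yl)oxy]-2-[(triisopropylsilyl)oxy]benzaldehyde
Product: 15 4-hydroxy-5-(2-methylbut-3-en-2-yl)-2-[(triisopropylsilyl)oxy]benzaldehyde
Conditions: PhNEt2, 190 °C, argon, short reaction time
Reagents that add atoms: none
Why: Aromatic Claisen rearrangement ([3,3]) of the prenyl ether with allylic transposition puts the 1,1-dimethylallyl group on an ortho carbon. C5 is unhindered, C3 lies between two oxygen substituents and the para position carries the formyl group. The weakly basic solvent and short heating limit abnormal Claisen rearrangement and cyclisation of the product phenol.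

Step 10
Reactants: 15 4-hydroxy-5-(2-methylbut-3-en-2-yl)-2-[(triisopropylsilyl)oxy]benzaldehyde
Product: 17 5-(2-methylbut-3-en-2-yl)-2,4-bis(prop-2-en-1-yloxy)benzaldehyde, via dihydroxy aldehyde 16 (not isolated)
Conditions: CsF (1.5 equiv), K2CO3 (2 equiv), allyl bromide (3 equiv), DMF, rt to 50 °C
Reagents that add atoms: allyl bromide, C=CCBr
Why: Fluoride cleaves the aryl silyl ether to the phenoxide and both phenoxides are O-allylated in the same flask (Williamson). Any silyl migration during step 9 is of no consequence, since both oxygens end as allyl ethers.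

Step 11
Reactants: 17 5-(2-methylbut-3-en-2-yl)-2,4-bis(prop-2-en-1-yloxy)benzaldehyde
Product: 18 1-(2-methoxyethenyl)-5-(2-methylbut-3-en-2-yl)-2,4-bis(prop-2-en-1-yloxy)benzene (E/Z mixture)
Conditions: Ph3P(CH2OMe)Cl, KOtBu, THF, 0 °C to rt
Reagents that add atoms: (methoxymethyl)triphenylphosphonium chloride, COC[P+](c1ccccc1)(c1ccccc1)c1ccccc1.[Cl-]
Why: Wittig olefination of a non-enolisable aldehyde with the methoxymethylidene ylide (one-carbon homologation); the enol ether is a storable form of the sensitive aldehyde.

Step 12
Reactants: 18 1-(2-methoxyethenyl)-5-(2-methylbut-3-en-2-yl)-2,4-bis(prop-2-en-1-yloxy)benzene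
Product: 19 2-[5-(2-methylbut-3-en-2-yl)-2,4-bis(prop-2-en-1-yloxy)phenyl]acetaldehyde
Conditions: 1 M HCl, THF, rt; used at once
Reagents that add atoms: water, O
Why: Acid-catalysed enol ether hydrolysis by protonation at the benzylic carbon and hydration of the oxocarbenium ion. No free phenol is present beside the 1,1-dimethylallyl group, so dilute acid should cause no cyclisation.

Step 13
Reactants: 10 2-(3-hydroxy-3-methylbutyl)-6-{[(4-methylphenyl)sulfonyl]methyl}-3-(prop-2-en-1-yloxy)phenol; 19 2-[5-(2-methylbut-3-en-2-yl)-2,4-bis(prop-2-en-1-yloxy)phenyl]acetaldehyde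
Product: 22 (3R)-8-(3-hydroxy-3-methylbutyl)-3-[5-(2-methylbut-3-en-2-yl)-2,4-bis(prop-2-en-1-yloxy)phenyl]-7-(prop-2-en-1-yloxy)-3,4-dihydro-2H-chromen-2-ol (anomeric mixture at C2), via ortho-quinone methide 20 (not isolated), via enamine 21 (not isolated)
Conditions: 19 (1.5 equiv), (R)-2-{diphenyl[(trimethylsilyl)oxy]methyl}pyrrolidine (20 mol %), K2CO3 (1.2 equiv), CH2Cl2, −20 °C; cold filtration through silica (Et2O), concentration below 0 °C
Reagents that add atoms: none
Why: K2CO3 deprotonates the phenol of 10 and 1,4-elimination of sulfinate releases the ortho-quinone methide 20, which the allyloxy group para to the methylene stabilises, while 19 condenses with the amine to the E-enamine 21. The β-carbon of 21 adds to the exocyclic methylene of 20 (Michael addition, bond C3–C4) and ring A regains aromaticity as a phenoxide. That phenoxide closes ring C by 6-exo-trig attack on the iminium carbon (bond O1–C2), and the water set free when 21 formed hydrolyses the N,O-acetal to the lactol and the free amine, so the ring is made stepwise and not by a concerted cycloaddition. The closest known reaction type is the secondary-amine-catalysed enantioselective formal [4+2] annulation of enolisable aldehydes with ortho-quinone methides released in situ from 2-(sulfonylalkyl)phenols, which gives chroman-2-ols; here the methide is unsubstituted and the enamine is aryl-conjugated. C3 is controlled by the catalyst alone: the CPh2(OSiMe3) group shields one face of the s-trans E-enamine, and with the (R)-amine attack from the open face should give the (3R) centre, whereas C2 forms as an anomeric mixture that is erased in step 14. The step needs C-alkylation of the enamine to win over N-alkylation of the amine, self-addition of 20 and aldol reaction of 19; slow release of 20 by a solid base, the excess of 19 (which keeps the amine bound as enamine) and the lower electrophilicity of the alkoxy-stabilised methide work in that direction. It also needs C3 to survive: the lactol masks the α-aryl aldehyde, the temperature is low, and amine and base are removed on cold silica before concentration.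

Step 14
Reactants: 22 (3R)-8-(3-hydroxy-3-methylbutyl)-3-[5-(2-methylbut-3-en-2-yl)-2,4-bis(prop-2-en-1-yloxy)phenyl]-7-(prop-2-en-1-yloxy)-3,4-dihydro-2H-chromen-2-ol
Product: 23 6-{(2R)-3-hydroxy-2-[5-(2-methylbut-3-en-2-yl)-2,4-bis(prop-2-en-1-yloxy)phenyl]propyl}-2-(3-hydroxy-3-methylbutyl)-3-(prop-2-en-1-yloxy)phenol
Conditions: NaBH4, THF/MeOH, −20 to 0 °C, directly on crude 22
Reagents that add atoms: none
Why: Borohydride reduces the lactol through its open hydroxy-aldehyde form faster than the α-aryl aldehyde can enolise, so C3 should be carried over unchanged; allyl ethers and alkenes are inert.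

Step 15
Reactants: 23 6-{(2R)-3-hydroxy-2-[5-(2-methylbut-3-en-2-yl)-2,4-bis(prop-2-en-1-yloxy)phenyl]propyl}-2-(3-hydroxy-3-methylbutyl)-3-(prop-2-en-1-yloxy)phenol
Product: 24 2-methyl-4-{(3R)-3-[5-(2-methylbut-3-en-2-yl)-2,4-bis(prop-2-en-1-yloxy)phenyl]-7-(prop-2-en-1-yloxy)-3,4-dihydro-2H-chromen-8-yl}butan-2-ol
Conditions: PPh3, DIAD, THF, 0 °C to rt
Reagents that add atoms: none
Why: Mitsunobu etherification: the primary alcohol is activated as its oxyphosphonium ion and displaced by the phenol in a 6-exo-tet closure of ring C. The tertiary alcohol does not react and C3 is not touched.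

Step 16
Reactants: 24 2-methyl-4-{(3R)-3-[5-(2-methylbut-3-en-2-yl)-2,4-bis(prop-2-en-1-yloxy)phenyl]-7-(prop-2-en-1-yloxy)-3,4-dihydro-2H-chromen-8-yl}butan-2-ol
Product: 25 4-[(3R)-7-hydroxy-8-(3-hydroxy-3-methylbutyl)-3,4-dihydro-2H-chromen-3-yl]-6-(2-methylbut-3-en-2-yl)benzene-1,3-diol
Conditions: Pd(PPh3)4 (10 mol %), morpholine (10 equiv), degassed THF, rt
Reagents that add atoms: none
Why: Palladium-catalysed deallylation: zerovalent palladium ionises each aryl allyl ether to a π-allyl complex and a phenoxide, and morpholine takes up the allyl group. The neutral conditions spare the tertiary alcohol, the 1,1-dimethylallyl group (which has no leaving group) and C3.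

## Compound list

1 | 2-iodobenzene-1,3-diol | Oc1cccc(O)c1I | starting material
2 | 1,3-bis(benzyloxy)-2-iodobenzene | Ic1c(OCc2ccccc2)cccc1OCc1ccccc1 | intermediate
3 | 2-methylbut-3-yn-2-ol | C#CC(C)(C)O | starting material
4 | 4-[2,6-bis(benzyloxy)phenyl]-2-methylbut-3-yn-2-ol | CC(C)(O)C#Cc1c(OCc2ccccc2)cccc1OCc1ccccc1 | intermediate
5 | 2-(3-hydroxy-3-methylbutyl)benzene-1,3-diol | CC(C)(O)CCc1c(O)cccc1O | intermediate
6 | 2-(3-hydroxy-3-methylbutyl)-3-(prop-2-en-1-yloxy)phenol | CC(C)(O)CCc1c(O)cccc1OCC=C | intermediate
7 | 2-hydroxy-3-(3-hydroxy-3-methylbutyl)-4-(prop-2-en-1-yloxy)benzaldehyde | O=Cc1ccc(OCC=C)c(CCC(C)(C)O)c1O | intermediate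
8 | sodium 4-methylbenzenesulfinate | Cc1ccc(S(=O)[O-])cc1.[Na+] | starting material
9 | 6-(hydroxymethyl)-2-(3-hydroxy-3-methylbutyl)-3-(prop-2-en-1-yloxy)phenol | OCc1ccc(OCC=C)c(CCC(C)(C)O)c1O | intermediate
10 | 2-(3-hydroxy-3-methylbutyl)-6-{[(4-methylphenyl)sulfonyl]methyl}-3-(prop-2-en-1-yloxy)phenol | Cc1ccc(S(=O)(=O)Cc2ccc(OCC=C)c(CCC(C)(C)O)c2O)cc1 | intermediate
11 | 2,4-dihydroxybenzaldehyde | O=Cc1ccc(O)cc1O | starting material
12 | 1-bromo-3-methylbut-2-ene (prenyl bromide) | CC(C)=CCBr | starting material
13 | 2-hydroxy-4-[(3-methylbut-2-en-1-yl)oxy]benzaldehyde | O=Cc1ccc(OCC=C(C)C)cc1O | intermediate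
14 | 4-[(3-methylbut-2-en-1-yl)oxy]-2-[(triisopropylsilyl)oxy]benzaldehyde | O=Cc1ccc(OCC=C(C)C)cc1O[Si](C(C)C)(C(C)C)C(C)C | intermediate
15 | 4-hydroxy-5-(2-methylbut-3-en-2-yl)-2-[(triisopropylsilyl)oxy]benzaldehyde | O=Cc1cc(C(C)(C)C=C)c(O)cc1O[Si](C(C)C)(C(C)C)C(C)C | intermediate
16 | 2,4-dihydroxy-5-(2-methylbut-3-en-2-yl)benzaldehyde | O=Cc1cc(C(C)(C)C=C)c(O)cc1O | intermediate
17 | 5-(2-methylbut-3-en-2-yl)-2,4-bis(prop-2-en-1-yloxy)benzaldehyde | O=Cc1cc(C(C)(C)C=C)c(OCC=C)cc1OCC=C | intermediate
18 | 1-(2-methoxyethenyl)-5-(2-methylbut-3-en-2-yl)-2,4-bis(prop-2-en-1-yloxy)benzene (E/Z mixture) | COC=Cc1cc(C(C)(C)C=C)c(OCC=C)cc1OCC=C | intermediate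
19 | 2-[5-(2-methylbut-3-en-2-yl)-2,4-bis(prop-2-en-1-yloxy)phenyl]acetaldehyde | O=CCc1cc(C(C)(C)C=C)c(OCC=C)cc1OCC=C | intermediate
20 | 2-(3-hydroxy-3-methylbutyl)-6-methylidene-3-(prop-2-en-1-yloxy)cyclohexa-2,4-dien-1-one | C=C1C=CC(OCC=C)=C(CCC(C)(C)O)C1=O | intermediate
21 | (2R)-2-{diphenyl[(trimethylsilyl)oxy]methyl}-1-{(E)-2-[5-(2-methylbut-3-en-2-yl)-2,4-bis(prop-2-en-1-yloxy)phenyl]ethenyl}pyrrolidine | C=CC(C)(C)c1cc(/C=C/N2CCC[C@@H]2C(c2ccccc2)(c2ccccc2)O[Si](C)(C)C)c(OCC=C)cc1OCC=C | intermediate
22 | (3R)-8-(3-hydroxy-3-methylbutyl)-3-[5-(2-methylbut-3-en-2-yl)-2,4-bis(prop-2-en-1-yloxy)phenyl]-7-(prop-2-en-1-yloxy)-3,4-dihydro-2H-chromen-2-ol (anomeric mixture at C2) | C=CC(C)(C)c1cc([C@@H]2C(O)Oc3c(ccc(OCC=C)c3CCC(C)(C)O)C2)c(OCC=C)cc1OCC=C | intermediate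
23 | 6-{(2R)-3-hydroxy-2-[5-(2-methylbut-3-en-2-yl)-2,4-bis(prop-2-en-1-yloxy)phenyl]propyl}-2-(3-hydroxy-3-methylbutyl)-3-(prop-2-en-1-yloxy)phenol | C=CC(C)(C)c1cc([C@H](CO)Cc2ccc(OCC=C)c(CCC(C)(C)O)c2O)c(OCC=C)cc1OCC=C | intermediate
24 | 2-methyl-4-{(3R)-3-[5-(2-methylbut-3-en-2-yl)-2,4-bis(prop-2-en-1-yloxy)phenyl]-7-(prop-2-en-1-yloxy)-3,4-dihydro-2H-chromen-8-yl}butan-2-ol | C=CC(C)(C)c1cc([C@@H]2COc3c(ccc(OCC=C)c3CCC(C)(C)O)C2)c(OCC=C)cc1OCC=C | intermediate
25 | 4-[(3R)-7-hydroxy-8-(3-hydroxy-3-methylbutyl)-3,4-dihydro-2H-chromen-3-yl]-6-(2-methylbut-3-en-2-yl)benzene-1,3-diol | C=CC(C)(C)c1cc([C@@H]2COc3c(ccc(O)c3CCC(C)(C)O)C2)c(O)cc1O | target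

## Step count and least certain steps

Total: 16 steps. Longest linear sequence: 10 steps (steps 1–6, then 13–16); the ring B branch (steps 7–12, then 13–16) is equally long.

**Step 13 (key step).** The most likely failure is partial loss of configuration at C3. The lactol can open to the α-aryl aldehyde and re-form an enamine with the amine still present. Low conversion is also possible if 20 is consumed by self-addition or by N-alkylation of the amine, or if 19 undergoes aldol condensation.

Fallback: an oxazolidinone-auxiliary (Evans) alkylation, setting out from 19 and 7 and returning at 23.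
- Pinnick oxidation of 19 (NaClO2, NaH2PO4, 2-methylbut-2-ene) should give [5-(2-methylbut-3-en-2-yl)-2,4-bis(prop-2-en-1-yloxy)phenyl]acetic acid F1. Via its mixed pivalic anhydride, F1 acylates lithiated (R)-4-benzyl-1,3-oxazolidin-2-one to give the N-acyl oxazolidinone F2.
- From 7, silylation of the phenol (tBuMe2SiCl, imidazole) gives the silyloxy aldehyde F3. Reduction (iBu2AlH, −78 °C) gives the benzylic alcohol F4, and PPh3/CBr4 gives the benzylic bromide F5.
- The sodium enolate of F2 (NaN(SiMe3)2, THF, −78 °C) is alkylated by F5 on the face away from the benzyl group of the auxiliary, which should give the alkylated imide F6 with the (R) centre. For this substituent pattern the (R)-auxiliary is the one expected to lead to (R).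
- LiBH4 removes the auxiliary to give the silyl-protected alcohol F7, and Bu4NF frees the phenol to give 23.

This costs about four more operations, but each is standard and the stereocentre never sits beside an aldehyde.

**Step 9.** The rearrangement may go in part to C3. The product phenol may also undergo abnormal Claisen rearrangement or cyclise onto the new alkene, and the prenyl ether may fragment on prolonged heating.

Fallback: fix the position with a halogen, setting out from 11 and returning at 17. Bromination of 11 (Br2, AcOH) should give 5-bromo-2,4-dihydroxybenzaldehyde F8. Silylation (tBuMe2SiCl, imidazole) gives the bis-silyl ether F9. A ligand-controlled γ-selective Suzuki–Miyaura coupling with prenylboronic acid pinacol ester (Pd(OAc)2, bulky biarylphosphine, K3PO4, aqueous THF) gives the 5-(2-methylbut-3-en-2-yl) bis-silyl ether F10. The conditions of step 10 (CsF, K2CO3, allyl bromide) convert F10 into 17.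

**Step 6.** The benzylic cation may be intercepted by another electron-rich ring (oligomerisation) before the sulfinate reaches it. A stronger acid than intended would risk cyclisation of the tertiary alcohol onto the phenol.

Fallback: avoid acid and the benzylic alcohol altogether, setting out from 6 and returning at 10. Mannich aminomethylation of 6 (aqueous formaldehyde, Me2NH, EtOH), ortho-directed by the phenol, gives the Mannich base F11. Methylation (MeI) gives the ammonium iodide F12. Warming F12 with 8 in DMF releases trimethylamine through the quinone methide, and sulfinate addition gives 10.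

**Step 4.** Over-alkylation and the statistical distribution limit throughput; the step is safe but wasteful.

Fallback: differentiate the two hydroxyls by chelation, setting out from 5 and returning at 7. Magnesium-mediated formylation of 5 itself (MgCl2, Et3N, paraformaldehyde) gives 2,4-dihydroxy-3-(3-hydroxy-3-methylbutyl)benzaldehyde F13. In F13 only the hydroxyl para to the formyl group is free of the hydrogen bond, so one equivalent of allyl bromide with K2CO3 should allylate it selectively to give 7.

**Step 16.** The freed resorcinol rings may be C-allylated by the π-allyl palladium intermediate if the scavenger is too slow. The hindered 4'-allyl ether may be cleaved incompletely, and the product may oxidise in air.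

Fallback: a two-stage removal without palladium, setting out from 24 and returning at 25. KOtBu in DMSO isomerises the three allyl ethers to the tris[(Z)-prop-1-enyl] ether F14; the 1,1-dimethylallyl group cannot isomerise. Brief hydrolysis in dilute aqueous HCl/acetone at room temperature then releases 25 and propanal; the acid exposure is far milder than what the cyclisations of the target require.

## Further compounds

F1 | step 13 | [5-(2-methylbut-3-en-2-yl)-2,4-bis(prop-2-en-1-yloxy)phenyl]acetic acid | OC(=O)Cc1cc(C(C)(C)C=C)c(OCC=C)cc1OCC=C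
F2 | step 13 | (4R)-4-benzyl-3-{[5-(2-methylbut-3-en-2-yl)-2,4-bis(prop-2-en-1-yloxy)phenyl]acetyl}-1,3-oxazolidin-2-one | O=C(Cc1cc(C(C)(C)C=C)c(OCC=C)cc1OCC=C)N1[C@H](Cc2ccccc2)COC1=O
F3 | step 13 | 2-[(tert-butyldimethylsilyl)oxy]-3-(3-hydroxy-3-methylbutyl)-4-(prop-2-en-1-yloxy)benzaldehyde | O=Cc1ccc(OCC=C)c(CCC(C)(C)O)c1O[Si](C)(C)C(C)(C)C
F4 | step 13 | 4-{2-[(tert-butyldimethylsilyl)oxy]-6-(hydroxymethyl)-3-(prop-2-en-1-yloxy)phenyl}-2-methylbutan-2-ol | OCc1ccc(OCC=C)c(CCC(C)(C)O)c1O[Si](C)(C)C(C)(C)C
F5 | step 13 | 4-{6-(bromomethyl)-2-[(tert-butyldimethylsilyl)oxy]-3-(prop-2-en-1-yloxy)phenyl}-2-methylbutan-2-ol | BrCc1ccc(OCC=C)c(CCC(C)(C)O)c1O[Si](C)(C)C(C)(C)C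
F6 | step 13 | (4R)-4-benzyl-3-[(2R)-3-{2-[(tert-butyldimethylsilyl)oxy]-3-(3-hydroxy-3-methylbutyl)-4-(prop-2-en-1-yloxy)phenyl}-2-[5-(2-methylbut-3-en-2-yl)-2,4-bis(prop-2-en-1-yloxy)phenyl]propanoyl]-1,3-oxazolidin-2-one | C=CC(C)(C)c1cc([C@@H](Cc2ccc(OCC=C)c(CCC(C)(C)O)c2O[Si](C)(C)C(C)(C)C)C(=O)N2[C@H](Cc3ccccc3)COC2=O)c(OCC=C)cc1OCC=C
F7 | step 13 | 4-{2-[(tert-butyldimethylsilyl)oxy]-6-{(2R)-3-hydroxy-2-[5-(2-methylbut-3-en-2-yl)-2,4-bis(prop-2-en-1-yloxy)phenyl]propyl}-3-(prop-2-en-1-yloxy)phenyl}-2-methylbutan-2-ol | C=CC(C)(C)c1cc([C@H](CO)Cc2ccc(OCC=C)c(CCC(C)(C)O)c2O[Si](C)(C)C(C)(C)C)c(OCC=C)cc1OCC=C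
F8 | step 9 | 5-bromo-2,4-dihydroxybenzaldehyde | O=Cc1cc(Br)c(O)cc1O
F9 | step 9 | 5-bromo-2,4-bis[(tert-butyldimethylsilyl)oxy]benzaldehyde | O=Cc1cc(Br)c(O[Si](C)(C)C(C)(C)C)cc1O[Si](C)(C)C(C)(C)C
F10 | step 9 | 2,4-bis[(tert-butyldimethylsilyl)oxy]-5-(2-methylbut-3-en-2-yl)benzaldehyde | O=Cc1cc(C(C)(C)C=C)c(O[Si](C)(C)C(C)(C)C)cc1O[Si](C)(C)C(C)(C)C
F11 | step 6 | 6-[(dimethylamino)methyl]-2-(3-hydroxy-3-methylbutyl)-3-(prop-2-en-1-yloxy)phenol | CN(C)Cc1ccc(OCC=C)c(CCC(C)(C)O)c1O
F12 | step 6 | [2-hydroxy-3-(3-hydroxy-3-methylbutyl)-4-(prop-2-en-1-yloxy)phenyl]-N,N,N-trimethylmethanaminium iodide | C[N+](C)(C)Cc1ccc(OCC=C)c(CCC(C)(C)O)c1O.[I-]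
F13 | step 4 | 2,4-dihydroxy-3-(3-hydroxy-3-methylbutyl)benzaldehyde | O=Cc1ccc(O)c(CCC(C)(C)O)c1O
F14 | step 16 | 2-methyl-4-[(3R)-3-{5-(2-methylbut-3-en-2-yl)-2,4-bis[(1Z)-prop-1-en-1-yloxy]phenyl}-7-[(1Z)-prop-1-en-1-yloxy]-3,4-dihydro-2H-chromen-8-yl]butan-2-ol | C=CC(C)(C)c1cc([C@@H]2COc3c(ccc(O/C=C\C)c3CCC(C)(C)O)C2)c(O/C=C\C)cc1O/C=C\C
A1 | alternative 1 | 6-[(2R)-2-{2,4-bis[(tert-butyldimethylsilyl)oxy]-5-(2-methylbut-3-en-2-yl)phenyl}-3-[(tert-butyldimethylsilyl)oxy]propyl]-2-{3-methyl-3-[(triethylsilyl)oxy]butyl}-3-[(triisopropylsilyl)oxy]phenol | C=CC(C)(C)c1cc([C@@H](Cc2ccc(O[Si](C(C)C)(C(C)C)C(C)C)c(CCC(C)(C)O[Si](CC)(CC)CC)c2O)CO[Si](C)(C)C(C)(C)C)c(O[Si](C)(C)C(C)(C)C)cc1O[Si](C)(C)C(C)(C)C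
A2 | alternative 1 | (3E,6R)-6-{2,4-bis[(tert-butyldimethylsilyl)oxy]-5-(2-methylbut-3-en-2-yl)phenyl}-7-[(tert-butyldimethylsilyl)oxy]-1-diazohept-3-en-2-one | C=CC(C)(C)c1cc([C@@H](C/C=C/C(=O)C=[N+]=[N-])CO[Si](C)(C)C(C)(C)C)c(O[Si](C)(C)C(C)(C)C)cc1O[Si](C)(C)C(C)(C)C
A3 | alternative 1 | triethyl({2-methyl-6-[(triisopropylsilyl)oxy]hex-5-yn-2-yl}oxy)silane | CC[Si](CC)(CC)OC(C)(C)CCC#CO[Si](C(C)C)(C(C)C)C(C)C
A4 | alternative 2 | 2-[(1R)-1-[2,4-bis(methoxymethoxy)-5-(2-methylbut-3-en-2-yl)phenyl]-2-(2,4-bis[(tert-butyldimethylsilyl)oxy]-3-{3-methyl-3-[(triethylsilyl)oxy]butyl}phenyl)ethyl]-4,4,5,5-tetramethyl-1,3,2-dioxaborolane | C=CC(C)(C)c1cc([C@@H](Cc2ccc(O[Si](C)(C)C(C)(C)C)c(CCC(C)(C)O[Si](CC)(CC)CC)c2O[Si](C)(C)C(C)(C)C)B2OC(C)(C)C(C)(C)O2)c(OCOC)cc1OCOC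
A5 | alternative 2 | [2,4-bis(methoxymethoxy)-5-(2-methylbut-3-en-2-yl)phenyl]lithium | [Li]c1cc(C(C)(C)C=C)c(OCOC)cc1OCOC
A6 | alternative 2 | 2-ethenyl-4,4,5,5-tetramethyl-1,3,2-dioxaborolane | C=CB1OC(C)(C)C(C)(C)O1
A7 | alternative 2 | 1-bromo-2,4-bis[(tert-butyldimethylsilyl)oxy]-3-{3-methyl-3-[(triethylsilyl)oxy]butyl}benzene | Brc1ccc(O[Si](C)(C)C(C)(C)C)c(CCC(C)(C)O[Si](CC)(CC)CC)c1O[Si](C)(C)C(C)(C)C
A8 | alternative 3 | (3R)-3-{4-hydroxy-5-(2-methylbut-3-en-2-yl)-2-[(triisopropylsilyl)oxy]phenyl}-8-(3-methylbut-2-en-1-yl)-3,4-dihydro-2H-chromen-7-ol | C=CC(C)(C)c1cc([C@@H]2COc3c(ccc(O)c3CC=C(C)C)C2)c(O[Si](C(C)C)(C(C)C)C(C)C)cc1O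
A9 | alternative 3 | (3R)-7-[(2-methylbut-3-en-2-yl)oxy]-3-{4-[(3-methylbut-2-en-1-yl)oxy]-2-[(triisopropylsilyl)oxy]phenyl}-3,4-dihydro-2H-chromene | CC(C)=CCOc1ccc([C@@H]2COc3cc(OC(C)(C)C=C)ccc3C2)c(O[Si](C(C)C)(C(C)C)C(C)C)c1
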